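## Analysis of the target

The target is a daucane-type sesquiterpenoid ester on a trans-fused hydroazulene: cyclopentane ring A (C1–C5) shares the C1–C5 bond with cycloheptane ring B (C1, C10, C9, C8, C7, C6, C5). There are six stereocentres: C1 (quaternary, angular methyl), C4 (tertiary carbinol with the isopropyl group), C5 (ring-fusion CH), C6 (secondary carbinol acylated by 4-hydroxybenzoic acid), C8 (tertiary carbinol with a methyl group) and C9 (secondary carbinol). With α defined as the face that carries the C1 methyl group, H-5 is β (trans fusion), the C4 hydroxyl is α and the isopropyl group β, and the C6 oxygen is β. The 8,9-diol is trans, with the C8 hydroxyl α (C8 methyl β) and the C9 hydroxyl β, so the tertiary C8 hydroxyl lies on the hindered face under the angular methyl. Sensitive points are the two tertiary alcohols (elimination in acid), the aryl ester (base, acyl shift to the C9 hydroxyl), the free phenol, and the C4 oxygen β to C6, which invites retro-aldol cleavage whenever C6 is a carbonyl and that oxygen is free. The difficulty lies in a seven-membered ring with five substituted carbons beside a quaternary centre, the contiguous array C4–C5–C6, and four hydroxyl groups of which one must be acylated. The strategy rests on C8: it is a methyl-bearing carbon between C9 and C7, and without it ring B shrinks to a six-membered ring (C1, C10, C9, C7, C6, C5) whose C6 carbinol is β to a C9 carbonyl. That is an aldol pattern, and a CH(CH3) unit beside the C9 carbonyl is what a one-carbon insertion with diazoethane supplies.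

## Retrosynthetic reasoning

**24 to 23.** Only the phenol protecting group is removed. The benzyl ether lets the acid 20 be coupled without self-condensation and survives the oxidation chemistry. It is cleaved last, when no alkene remains.

**23 to 22 to 21 (C8–O bond).** The C8 hydroxyl lies on the α-face, the concave face under the angular methyl, where no external oxidant delivers oxygen. Electrophilic oxygenation of an enol derivative of the C9 ketone such as 15 would therefore place oxygen on the β-face and give the C8 epimer. An epoxide on the open β-face (22) solves both centres with one facial preference. Hydrolytic opening at tertiary C8 with inversion puts the hydroxyl α, and the C9–O bond of the epoxide stays β. The epoxide comes from the C8=C9 alkene 21.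

**21 to 19 and 20, 19 to 18 (ester bond and silyl ethers).** In diol 19 only the C6 hydroxyl is secondary, so acylation needs no further differentiation. Both silyl ethers of 18 are removed in one operation, because a hindered secondary and a hindered tertiary silyl ether cannot be told apart reliably.

**18 to 17 to 15 to 14 (removal of the C9 oxygen).** The C8=C9 alkene is traced to the C9 ketone 14 through enol triflate 17. The position of the alkene is fixed by thermodynamic enolisation toward the more substituted C8 (enol silane 15, lithium enolate 16). Enolisation toward C10 would put a double bond beside quaternary C1.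

**14 to 11 and 13 (key disconnection, C8–C9 and C7–C8).** C8 is excised with its methyl group as diazoethane 13, which leaves six-membered ketone 11. The cut is made here because direct end-to-end closure of the seven-membered ring has no good retron, whereas the six-membered ring is an aldol product. The forward reaction must insert the carbon on the C7 side of the carbonyl and only once. Diazoethane 13 comes from nitrosourea 12.

**11 to 10 to 9 (C6–C7 bond).** The β-silyloxy ketone is an aldol of keto aldehyde 9. In the chair of the trans-fused product the C6 oxygen is equatorial, so the required 6β configuration is the favoured one. The trans fusion is already fixed by C1 and C5 in 9.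

**9 to 8 to 5 and 6 (C9 oxygen, C1–C10 bond).** The methyl ketone is the oxidation product of a terminal alkene. The allyl group of 8 is attached to C1 by conjugate addition of the allyl unit of 6 to enal 5, which creates the quaternary centre. The forward step must add 1,4 to an aldehyde and from the β-face, and C5 is then set by equilibration.

**5 to 4 to 2 to 1 (ring A).** The cyclopentene carbaldehyde is the aldol condensation product of keto aldehyde 4, which is the ozonolysis product of the cyclohexene in 2. C4 of (S)-terpinen-4-ol 1 becomes C4 of the target and is the only source of chirality. Its oxygen is silylated first so that it cannot leave or trigger retro-aldol cleavage in the carbonyl chemistry.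

## Alternatives that were turned down

**Alternative 1:** Ring A is cut at C1–C2 and C4–C5. This removes C2–C3–C4 as a homoenolate unit and leaves ring B as the symmetric 3,6-dimethylcyclohepta-2,6-dienone A1.
- Forward step: 1-isopropylcyclopropanol A2 is opened by ZnEt2 to the zinc homoenolate A3. Cu(OTf)2 with a chiral phosphoramidite transfers it to C1 of A1, and after O-silylation at C6 a TiCl4-promoted aldol of C5 onto the C4 ketone closes ring A to give A4.
- For it: it is the shortest way to the bicycle, it is catalyst-controlled, and ring B arrives with its C8 methyl. On step count to the core it is stronger than the chosen route.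
- Against it: a zinc homoenolate is a weak nucleophile, and forming a quaternary centre on a β,β-disubstituted cycloheptadienone with it lies outside what copper-catalysed additions are known to do. The aldol must give the trans fusion and the C4 hydroxyl syn to the methyl, whereas five-ring closures of this kind favour the cis bicycle. C5 stays epimerisable beside the C6 ketone, and the tertiary aldol can revert.
- What remains after A4: it has no C9 oxygen, C6 is at the ketone level, and the alkene sits at C7=C8, so a long adjustment remains.
- In its place the chosen route takes C4 from the chiral pool, sets the fusion by aldehyde equilibration and a chair aldol, and installs the C6 oxygen with defined configuration during ring formation.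

**Alternative 2:** Both rings are cut at once at C1–C5 and C7–C8, which gives the open-chain chloromethyl ketone A5 carrying a 2-silyloxy diene.
- Forward step: LiClO4 and Et3N convert A5 into the C5–C6–C7 oxyallyl cation A6, which adds across the diene termini C1 and C8 in an intramolecular (4+3) cycloaddition to give A7.
- For it: two rings, the quaternary centre and several stereocentres form in one step, and A7 carries differentiated oxygen at C6 and C9 and the C8 methyl. In gain of complexity per step it is clearly stronger.
- Against it: the outcome depends on a transition state with many variables. C1 is a trisubstituted diene terminus, the only controlling stereocentre (C4) is fully substituted with two groups of similar effective size, and the trans fusion needs the extended approach, whereas three-atom tethers commonly give cis products or mixtures. The cation can also alkylate the enol silane stepwise without closing. A5 itself needs an enantioselective synthesis of the tertiary carbinol and a geometrically defined dienol ether, and the C8 hydroxyl is still missing afterwards.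
- In its place the chosen route uses separate ring-forming steps whose stereochemical course can be predicted.

**Alternative 3:** The C1–C10 bond is cut by a retro-[3,3] shift, which traces ring B to the seven-membered β-keto lactone A8 attached through C6 to the cyclopentene.
- Forward step: thermal Carroll rearrangement (xylene, catalytic NaOAc) of the enol form of A8 bonds C10 to C1 while C6–O breaks, and decarboxylation gives A9 with a C5=C6 alkene and the C9 ketone.
- For it: the quaternary centre is made intramolecularly with suprafacial chirality transfer from C6, and the C8 carbinol arrives with its configuration beside a C9 ketone that a hydroxyl-directed reduction could turn into the trans-diol. On both points it is stronger than the steric argument of step 4 and the epoxide detour of steps 10–16.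
- Against it: the C6 oxygen that the target needs is consumed. It must be returned by hydroboration of the C5=C6 alkene on the β-face, which the C4 isopropyl group screens. The rearrangement must form a quaternary centre at a tetrasubstituted alkene terminus through a strained bicyclic transition state at high temperature. A8 needs two separately made stereocentres and a medium-ring lactonisation.
- In its place the chosen route keeps the C6 oxygen from the aldol onward and needs one chiral starting material.

Key step: step 9

Assumption: (S)-terpinen-4-ol is taken as available in high enantiomeric purity, and ketone 14 is drawn as its 8β-methyl epimer although either C8 epimer or a mixture serves, because C8 becomes trigonal in step 10.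

## Route

Step 1
Reactants: 1 (S)-terpinen-4-ol
Product: 2 (S)-terpinen-4-ol triethylsilyl ether
Conditions: TESOTf, 2,6-lutidine, CH2Cl2, 0 °C → rt
Reagents that add atoms: triethylsilyl trifluoromethanesulfonate (TESOTf), CC[Si](CC)(CC)OS(=O)(=O)C(F)(F)F
Why: Silylation of a hindered tertiary alcohol with a silyl triflate; the ether prevents retro-aldol cleavage and loss of the C4 oxygen in the carbonyl chemistry that follows and later screens the α-face of ring A.

Step 2
Reactants: 2 (S)-terpinen-4-ol triethylsilyl ether
Product: 4 3-isopropyl-6-oxo-3-(triethylsilyloxy)heptanal (C4 of the target unchanged from 1), via secondary ozonide 3 (not isolated)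
Conditions: O3, CH2Cl2, −78 °C; then PPh3, −78 °C → rt
Reagents that add atoms: ozone, [O-][O+]=O
Why: Ozonolysis of the only alkene with reductive work-up gives the 1,6-keto aldehyde; the quaternary stereocentre is not involved.

Step 3
Reactants: 4 3-isopropyl-6-oxo-3-(triethylsilyloxy)heptanal
Product: 5 5-isopropyl-2-methyl-5-(triethylsilyloxy)cyclopent-1-ene-1-carbaldehyde (C1=C5 alkene, C6 formyl group, C4 as in 1)
Conditions: piperidine (cat.), AcOH (cat.), toluene, 60 °C
Reagents that add atoms: none
Why: Amine-catalysed intramolecular aldol condensation, in which the aldehyde enamine closes 5-exo onto the methyl ketone and water is lost toward C1; the silyl ether at C4 is a poorer leaving group than the new aldol hydroxyl, so the double bond forms at C1=C5.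

Step 4
Reactants: 5 5-isopropyl-2-methyl-5-(triethylsilyloxy)cyclopent-1-ene-1-carbaldehyde; 6 allylmagnesium bromide
Product: 8 1β-allyl-4β-isopropyl-1α-methyl-4α-(triethylsilyloxy)cyclopentane-5α-carbaldehyde (H-5 β), via trimethylsilyl enol ether 7 (not isolated)
Conditions: 6, CuBr·SMe2, LiCl, TMSCl, THF, −78 °C; then K2CO3, MeOH, rt
Reagents that add atoms: none
Why: TMSCl-accelerated conjugate addition of an allylcopper reagent to a β,β-disubstituted unsaturated carbonyl compound, chosen over a Hosomi–Sakurai reaction because an allylsilane with a Lewis acid would attack the aldehyde carbon 1,2. The quaternary centre C1 is set by the C4 silyl ether: the isopropyl group turns its C–H over the ring and the SiEt3 group lies under the α-face, so the allyl group enters from the β-face. Methanolic K2CO3 cleaves enol silane 7 and equilibrates C5 so that the formyl group is trans to the allyl and isopropyl groups.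

Step 5
Reactants: 8 1β-allyl-4β-isopropyl-1α-methyl-4α-(triethylsilyloxy)cyclopentane-5α-carbaldehyde
Product: 9 4β-isopropyl-1α-methyl-1β-(2-oxopropyl)-4α-(triethylsilyloxy)cyclopentane-5α-carbaldehyde
Conditions: PdCl2 (10 mol%), CuCl, O2 (1 atm), DMF/H2O 7:1, rt
Reagents that add atoms: water, O
Why: Tsuji–Wacker oxidation of the terminal alkene gives the methyl ketone with Markovnikov selectivity; the hindered aldehyde and the tertiary silyl ether tolerate the conditions.

Step 6
Reactants: 9 4β-isopropyl-1α-methyl-1β-(2-oxopropyl)-4α-(triethylsilyloxy)cyclopentane-5α-carbaldehyde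
Product: 10 trans-fused 6β-hydroxy-4β-isopropyl-1α-methyl-4α-(triethylsilyloxy)hydrindan-9-one (six-membered ring C1, C10, C9, C7, C6, C5)
Conditions: LiN(SiMe3)2, THF, −78 °C; then AcOH, −78 °C
Reagents that add atoms: none
Why: Intramolecular aldol addition: the base removes a proton from the unhindered methyl group (C7) and the enolate closes a six-membered ring onto the C6 aldehyde. In the chair the new oxygen is equatorial (6β), because the axial position is syn-axial to the C1 methyl. The low temperature avoids epimerisation of the hindered C5–H and dehydration, so the trans fusion of 9 is kept.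

Step 7
Reactants: 10 trans-fused 6β-hydroxy-4β-isopropyl-1α-methyl-4α-(triethylsilyloxy)hydrindan-9-one
Product: 11 trans-fused 6β-(tert-butyldimethylsilyloxy)-4β-isopropyl-1α-methyl-4α-(triethylsilyloxy)hydrindan-9-one
Conditions: TBSOTf, 2,6-lutidine, CH2Cl2, −78 → 0 °C
Reagents that add atoms: tert-butyldimethylsilyl trifluoromethanesulfonate (TBSOTf), CC(C)(C)[Si](C)(C)OS(=O)(=O)C(F)(F)F
Why: Silylation of the hindered secondary aldol hydroxyl with a silyl triflate at low temperature blocks retro-aldol cleavage and dehydration before the Lewis-acid step.

Step 8
Reactants: 12 N-ethyl-N-nitrosourea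
Product: 13 diazoethane (dried toluene solution, not concentrated)
Conditions: 40% aq. KOH, toluene, 0 °C; organic layer decanted and dried over KOH pellets
Reagents that add atoms: none
Why: Base-induced decomposition of an N-alkyl-N-nitrosourea is the standard preparation of a non-stabilised diazoalkane; the cold solution is used at once.

Step 9
Reactants: 11 trans-fused 6β-(tert-butyldimethylsilyloxy)-4β-isopropyl-1α-methyl-4α-(triethylsilyloxy)hydrindan-9-one; 13 diazoethane
Product: 14 trans-fused hydroazulen-9-one with ring B complete: 6β-(tert-butyldimethylsilyloxy)-4β-isopropyl-1α,8-dimethyl-4α-(triethylsilyloxy) (8β-methyl drawn)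
Conditions: Sc(OTf)3 (10 mol%), toluene/CH2Cl2, −78 °C
Reagents that add atoms: none
Why: Sc(OTf)3 binds the C9 carbonyl, the nucleophilic carbon of 13 adds to C9, and the resulting β-oxido diazonium ion loses N2 in concert with a 1,2-shift of the ring bond anti to the C–N bond; the closest known reaction type is the Lewis-acid-catalysed homologation of cycloalkanones with diazoalkanes (Tiffeneau–Demjanov-type ring expansion). Ring B is not closed end to end but arises by enlargement of the six-membered ring, the addition making C8–C9 and the shift making C7–C8. The step needs migration of C7 and not C10. In the adduct the methyl group of the incoming carbon avoids the C10 side, which is neopentyl and flanked by the axial C1 methyl, so the departing N2 lies anti to the C9–C7 bond and C7 moves. The inductive pull of the C6 silyloxy group on C7 works against this and is the main uncertainty. A single insertion is expected because the α-branched ketone 14 is more hindered toward a second addition than 11, and the low temperature with a catalytic Lewis acid limits epoxide formation, silyl loss and β-elimination of the C6 silyloxy group. The new stereocentre C8 results from the face of addition and the rotamer that rearranges and is not controlled on purpose, since it is erased in step 10. C1, C4, C5 and C6 are not touched.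

Step 10
Reactants: 14 trans-fused hydroazulen-9-one
Product: 15 9-(trimethylsilyloxy)-Δ8 enol ether of 14
Conditions: TMSCl, NaI, Et3N, MeCN, rt
Reagents that add atoms: chlorotrimethylsilane (TMSCl), C[Si](C)(C)Cl
Why: Iodotrimethylsilane formed in the flask with Et3N gives the thermodynamic, more substituted enol silane toward C8; enolisation toward C10 is disfavoured because it would place a double bond beside quaternary C1.

Step 11
Reactants: 15 9-(trimethylsilyloxy)-Δ8 enol ether
Product: 17 Δ8-en-9-yl trifluoromethanesulfonate, via lithium enolate 16 (not isolated)
Conditions: MeLi, THF, 0 °C; then PhNTf2, −78 °C → rt; aq. NH4Cl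
Reagents that add atoms: N-phenylbis(trifluoromethanesulfonimide) (PhNTf2), O=S(=O)(N(c1ccccc1)S(=O)(=O)C(F)(F)F)C(F)(F)F
Why: MeLi cleaves the O–Si bond to the regiodefined lithium enolate, which is O-sulfonylated without equilibration, so the C8=C9 position is carried over.

Step 12
Reactants: 17 Δ8-en-9-yl trifluoromethanesulfonate
Product: 18 6β-(tert-butyldimethylsilyloxy)-4β-isopropyl-1α,8-dimethyl-4α-(triethylsilyloxy)-trans-hydroazul-8-ene
Conditions: Pd(OAc)2 (5 mol%), PPh3, HCO2H, Bu3N, DMF, 60 °C
Reagents that add atoms: none
Why: Palladium-catalysed formate reduction of an enol triflate (oxidative addition to zerovalent palladium, formate-to-hydride exchange with loss of CO2, reductive elimination) gives the trisubstituted C8=C9 alkene without double-bond migration.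

Step 13
Reactants: 18 bis-silyl ether of the Δ8 alkene
Product: 19 4β-isopropyl-1α,8-dimethyl-trans-hydroazul-8-ene-4α,6β-diol
Conditions: Bu4NF, THF, 50 °C; aq. NH4Cl
Reagents that add atoms: none
Why: Fluoride removes both silyl ethers in one operation, which avoids having to differentiate a hindered secondary from a hindered tertiary silyl ether; the alkene and the tertiary alcohol are inert.

Step 14
Reactants: 19 4β-isopropyl-1α,8-dimethyl-trans-hydroazul-8-ene-4α,6β-diol; 20 4-(benzyloxy)benzoic acid
Product: 21 6β-[4-(benzyloxy)benzoyloxy]-4β-isopropyl-1α,8-dimethyl-trans-hydroazul-8-en-4α-ol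
Conditions: 20, DCC, DMAP, CH2Cl2, rt
Reagents that add atoms: none
Why: Steglich esterification; the C6 hydroxyl is the only secondary alcohol, and the tertiary C4 hydroxyl beside the isopropyl group is not acylated under these conditions.

Step 15
Reactants: 21 6β-[4-(benzyloxy)benzoyloxy]-4β-isopropyl-1α,8-dimethyl-trans-hydroazul-8-en-4α-ol
Product: 22 8β,9β-epoxide of 21
Conditions: mCPBA, NaHCO3, CH2Cl2, 0 °C
Reagents that add atoms: 3-chloroperbenzoic acid (mCPBA), OOC(=O)c1cccc(Cl)c1
Why: Prilezhaev epoxidation; in the chair of ring B the axial C1 methyl lies over the α-face of C9, so the peracid approaches the convex β-face. This fixes the C9 oxygen as β and places the C8 oxygen provisionally β.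

Step 16
Reactants: 22 8β,9β-epoxide
Product: 23 6β-[4-(benzyloxy)benzoyloxy]-4β-isopropyl-1α,8β-dimethyl-trans-hydroazulane-4α,8α,9β-triol
Conditions: HClO4 (cat.), THF/H2O 3:1, 0 °C → rt
Reagents that add atoms: water, O
Why: Acid-catalysed epoxide hydrolysis; water attacks the tertiary, more cationic C8 anti to the breaking C–O bond, so C8 is inverted (hydroxyl α, methyl β) and C9 keeps its β oxygen, which gives the trans-diol. Attack at C9 is disfavoured because it is secondary and would pass syn-axial to the C1 methyl.

Step 17
Reactants: 23 6β-[4-(benzyloxy)benzoyloxy]-4β-isopropyl-1α,8β-dimethyl-trans-hydroazulane-4α,8α,9β-triol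
Product: 24 target CNP0197754.1
Conditions: H2 (1 atm), 10% Pd/C, EtOAc, rt
Reagents that add atoms: none
Why: Hydrogenolysis of the benzyl aryl ether frees the phenol; the benzoate ester and the alcohols are not reduced and no alkene remains.

## Compound list

1 | (S)-terpinen-4-ol | CC(C)[C@]1(O)CCC(C)=CC1 | starting material
2 | (S)-terpinen-4-ol triethylsilyl ether | CC(C)[C@]1(O[Si](CC)(CC)CC)CCC(C)=CC1 | intermediate
3 | secondary ozonide of 2 (mixture at the new centres) | CC(C)[C@]1(O[Si](CC)(CC)CC)CCC2(C)OOC(C1)O2 | intermediate
4 | 3-isopropyl-6-oxo-3-(triethylsilyloxy)heptanal | CC(C)[C@](O[Si](CC)(CC)CC)(CCC(C)=O)CC=O | intermediate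
5 | 5-isopropyl-2-methyl-5-(triethylsilyloxy)cyclopent-1-ene-1-carbaldehyde | CC(C)[C@]1(O[Si](CC)(CC)CC)CCC(C)=C1C=O | intermediate
6 | allylmagnesium bromide | C=CC[Mg]Br | starting material
7 | trimethylsilyl enol ether of 8 (C5=C6) | CC(C)[C@]1(O[Si](CC)(CC)CC)CC[C@](C)(CC=C)C1=CO[Si](C)(C)C | intermediate
8 | 1β-allyl-4β-isopropyl-1α-methyl-4α-(triethylsilyloxy)cyclopentane-5α-carbaldehyde | CC(C)[C@]1(O[Si](CC)(CC)CC)CC[C@](C)(CC=C)[C@H]1C=O | intermediate
9 | 4β-isopropyl-1α-methyl-1β-(2-oxopropyl)-4α-(triethylsilyloxy)cyclopentane-5α-carbaldehyde | CC(C)[C@]1(O[Si](CC)(CC)CC)CC[C@](C)(CC(C)=O)[C@H]1C=O | intermediate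
10 | trans-fused 6β-hydroxy-hydrindan-9-one, 4α-triethylsilyl ether | CC(C)[C@]1(O[Si](CC)(CC)CC)CC[C@]2(C)CC(=O)C[C@H](O)[C@H]21 | intermediate
11 | trans-fused hydrindan-9-one, 4α-triethylsilyl and 6β-tert-butyldimethylsilyl ethers | CC(C)[C@]1(O[Si](CC)(CC)CC)CC[C@]2(C)CC(=O)C[C@H](O[Si](C)(C)C(C)(C)C)[C@H]21 | intermediate
12 | N-ethyl-N-nitrosourea | CCN(N=O)C(N)=O | starting material
13 | diazoethane | CC=[N+]=[N-] | intermediate
14 | ring-expanded 9-ketone with the C8 methyl (8β drawn) | CC(C)[C@]1(O[Si](CC)(CC)CC)CC[C@]2(C)CC(=O)[C@H](C)C[C@H](O[Si](C)(C)C(C)(C)C)[C@H]21 | intermediate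
15 | 9-(trimethylsilyloxy)-Δ8 enol ether | CC(C)[C@]1(O[Si](CC)(CC)CC)CC[C@]2(C)CC(O[Si](C)(C)C)=C(C)C[C@H](O[Si](C)(C)C(C)(C)C)[C@H]21 | intermediate
16 | lithium Δ8-enolate | CC(C)[C@]1(O[Si](CC)(CC)CC)CC[C@]2(C)CC(O[Li])=C(C)C[C@H](O[Si](C)(C)C(C)(C)C)[C@H]21 | intermediate
17 | Δ8-en-9-yl trifluoromethanesulfonate | CC(C)[C@]1(O[Si](CC)(CC)CC)CC[C@]2(C)CC(OS(=O)(=O)C(F)(F)F)=C(C)C[C@H](O[Si](C)(C)C(C)(C)C)[C@H]21 | intermediate
18 | Δ8 alkene, bis-silyl ether | CC(C)[C@]1(O[Si](CC)(CC)CC)CC[C@]2(C)CC=C(C)C[C@H](O[Si](C)(C)C(C)(C)C)[C@H]21 | intermediate
19 | Δ8 alkene 4α,6β-diol | CC(C)[C@]1(O)CC[C@]2(C)CC=C(C)C[C@H](O)[C@H]21 | intermediate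
20 | 4-(benzyloxy)benzoic acid | O=C(O)c1ccc(OCc2ccccc2)cc1 | starting material
21 | Δ8 alkene 6β-[4-(benzyloxy)benzoate] | CC(C)[C@]1(O)CC[C@]2(C)CC=C(C)C[C@H](OC(=O)c3ccc(OCc4ccccc4)cc3)[C@H]21 | intermediate
22 | 8β,9β-epoxide of 21 | CC(C)[C@]1(O)CC[C@]2(C)C[C@@H]3O[C@]3(C)C[C@H](OC(=O)c4ccc(OCc5ccccc5)cc4)[C@H]21 | intermediate
23 | 4α,8α,9β-triol 6β-[4-(benzyloxy)benzoate] | CC(C)[C@]1(O)CC[C@]2(C)C[C@H](O)[C@@](C)(O)C[C@H](OC(=O)c3ccc(OCc4ccccc4)cc3)[C@H]21 | intermediate
24 | CNP0197754.1 | CC(C)[C@]1(O)CC[C@]2(C)C[C@H](O)[C@@](C)(O)C[C@H](OC(=O)c3ccc(O)cc3)[C@H]21 | target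

## Step count and least certain steps

Total step count: 17, of which 16 are on the main line and one (step 8) prepares diazoethane 13. Longest linear sequence: 16 steps, from 1 to 24 through steps 1–7 and 9–17.

**Step 9 (key step).** The most likely failure is migration of C10 in place of C7, because both α-carbons are CH2 groups and the C6 silyloxy group lowers the migratory aptitude of C7; a second insertion into 14 is the other risk. The fallback sets out from 11 and fixes the regiochemistry through an enol derivative and not through migratory aptitude. Kinetic enolisation with LiN(iPr)2 in the presence of TMSCl (THF, −78 °C) should take the less hindered C7 proton and give the C7=C9 trimethylsilyl enol ether F1. Ethylidene transfer (CH3CHI2, Et2Zn, CH2Cl2, 0 °C) gives the methyl-substituted siloxycyclopropane F2. FeCl3 in DMF cleaves its internal C7–C9 bond (Ito–Saegusa ring expansion) to the β-chloro ketone F3, and NaOAc in warm MeOH eliminates to the 8-methyl-7-en-9-one F4. Hydrogenation (H2, Pd/C, EtOAc) saturates the enone and comes back to the route at 14.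

**Step 4.** The likely failures are 1,2-addition of the allyl nucleophile to the aldehyde carbon in preference to attack at the fully substituted C1, and attack from the α-face if the silyl group screens less than argued. The fallback sets out from 5 and uses the 1,2-addition. Reagent 6 alone (THF, −78 °C) gives the dienol F5 as a mixture at C6. KH with 18-crown-6 in THF (0 °C → rt, kept cold at first to limit silyl transfer between the two oxygen atoms) triggers an anionic oxy-Cope rearrangement that moves the allyl group to C1 across the same β-face. Protonation and equilibration with K2CO3 in MeOH come back to the route at 8.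

**Step 6.** The likely failures are epimerisation at C5 ahead of ring closure, which would lead to the cis-fused ketone, and dehydration of the aldol under basic conditions. The fallback sets out from 9 and closes the ring under Lewis-acid conditions. Soft enolisation (TMSOTf, Et3N, CH2Cl2, −78 °C) should give the terminal trimethylsilyl enol ether F6 of the methyl ketone, the hindered aldehyde being left alone. BF3·OEt2 (CH2Cl2, −78 °C) then promotes an intramolecular Mukaiyama aldol that comes back to the route at 10 after aqueous work-up.

**Step 15.** The likely failure is poor facial selectivity if ring B reacts through a boat conformer in which the α-face is open. The fallback sets out from 19 and adds a directing group to the steric bias. The free 6β-hydroxyl, homoallylic to C8, directs VO(acac)2 with t-BuOOH (CH2Cl2, 0 °C) to the β-face and gives the epoxy diol F7. Esterification with 20 as in step 14 comes back to the route at 22.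

**Step 16.** The likely failures are cationic side reactions of the protonated epoxide (hydride shift to a C9 ketone, elimination to allylic alcohols, ionisation of the tertiary C4 alcohol) and opening at C9. The fallback sets out from 21 and avoids a free carbocation. Oxymercuration with Hg(OAc)2 in THF/H2O adds hydroxyl to tertiary C8 from the α-face and mercury to C9 on the β-face (anti addition), which gives the organomercurial F8. Oxidative demercuration (NaBH4, O2, DMF) replaces mercury by hydroxyl through a C9 radical that should be trapped by O2 on the open β-face, and comes back to the route at 23.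

## Further compounds

F1 | step 9 | C7=C9 trimethylsilyl enol ether of 11 | CC(C)[C@]1(O[Si](CC)(CC)CC)CC[C@]2(C)CC(O[Si](C)(C)C)=C[C@H](O[Si](C)(C)C(C)(C)C)[C@H]21
F2 | step 9 | methyl-substituted siloxycyclopropane across C7–C9 (mixture at the cyclopropane centres) | CC(C)[C@]1(O[Si](CC)(CC)CC)CC[C@]2(C)CC3(O[Si](C)(C)C)C(C)C3[C@H](O[Si](C)(C)C(C)(C)C)[C@H]21
F3 | step 9 | ring-expanded 7-chloro-8-methyl-9-ketone | CC(C)[C@]1(O[Si](CC)(CC)CC)CC[C@]2(C)CC(=O)C(C)C(Cl)[C@H](O[Si](C)(C)C(C)(C)C)[C@H]21
F4 | step 9 | ring-expanded 8-methyl-7-en-9-one | CC(C)[C@]1(O[Si](CC)(CC)CC)CC[C@]2(C)CC(=O)C(C)=C[C@H](O[Si](C)(C)C(C)(C)C)[C@H]21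
F5 | step 4 | 1,2-adduct of 5 with the allyl group at C6 (dienol, C6 mixture) | CC(C)[C@]1(O[Si](CC)(CC)CC)CCC(C)=C1C(O)CC=C
F6 | step 6 | terminal trimethylsilyl enol ether of the methyl ketone of 9 | CC(C)[C@]1(O[Si](CC)(CC)CC)CC[C@](C)(CC(=C)O[Si](C)(C)C)[C@H]1C=O
F7 | step 15 | 8β,9β-epoxide of diol 19 | CC(C)[C@]1(O)CC[C@]2(C)C[C@@H]3O[C@]3(C)C[C@H](O)[C@H]21
F8 | step 16 | 9β-(acetoxymercurio)-8α-hydroxy adduct of 21 | CC(C)[C@]1(O)CC[C@]2(C)C[C@H]([Hg]OC(C)=O)[C@@](C)(O)C[C@H](OC(=O)c3ccc(OCc4ccccc4)cc3)[C@H]21
A1 | alternative 1 | 3,6-dimethylcyclohepta-2,6-dienone | O=C1C=C(C)CCC(C)=C1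
A2 | alternative 1 | 1-isopropylcyclopropanol | CC(C)C1(O)CC1
A3 | alternative 1 | ethylzinc homoenolate of A2 | CC[Zn]CCC(=O)C(C)C
A4 | alternative 1 | trans-fused hydroazulen-6-one with C4 carbinol and C7=C8 enone | CC(C)[C@]1(O)CC[C@]2(C)CCC(C)=CC(=O)[C@H]21
A5 | alternative 2 | open-chain chloromethyl ketone with the 2-silyloxy diene | CC(C)[C@@](O[Si](CC)(CC)CC)(CC(=O)CCl)CCC(C)=CC(O[Si](C(C)C)(C(C)C)C(C)C)=CC
A6 | alternative 2 | C5–C6–C7 oxyallyl cation from A5 | CC(C)[C@@](O[Si](CC)(CC)CC)(C=C([O-])[CH2+])CCC(C)=CC(O[Si](C(C)C)(C(C)C)C(C)C)=CC
A7 | alternative 2 | trans-fused hydroazulen-6-one with C9 silyl enol ether and C8 methyl | CC(C)[C@]1(O[Si](CC)(CC)CC)CC[C@]2(C)C=C(O[Si](C(C)C)(C(C)C)C(C)C)[C@H](C)CC(=O)[C@H]21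
A8 | alternative 3 | seven-membered β-keto lactone on the cyclopentene | CC(C)[C@]1(O[Si](CC)(CC)CC)CCC(C)=C1[C@@H]1C[C@](C)(O[Si](CC)(CC)CC)C(=O)CC(=O)O1
A9 | alternative 3 | hydroazulene with C5=C6 alkene, C9 ketone and C8 silyloxy methyl carbinol | CC(C)[C@]1(O[Si](CC)(CC)CC)CC[C@]2(C)CC(=O)[C@@](C)(O[Si](CC)(CC)CC)CC=C21
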